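## Retrosynthetic overview

1. Rings C and D (cyclopentane and ester-bearing cyclohexene) close last, by an intramolecular Diels–Alder reaction of a trans-7,8-disubstituted cis-bicyclo[4.2.0]octa-2,4-diene whose (2E,4E)-dienoate arm is endo and whose decenyl chain is exo.
2. Rings A and B (cyclobutane and cyclohexadiene) form together by thermal 6π electrocyclisation of a trans-7,8-disubstituted cycloocta-1,3,5-triene; the eight-membered ring is bought as cyclooctatetraene.
3. Key bond (ring carbon to side-chain CH2, reversed polarity): an 8-alkylcyclooctatrienyl carbanion is alkylated by methyl 6-bromosorbate, a doubly vinylogous enolonium (a6) equivalent. The ε-carbon of a dienoate is normally the nucleophilic end of its dienolate, so two donor carbons are joined. A chiral diamine on lithium is meant to choose between the two enantiotopic termini of the meso anion and so set the absolute configuration.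
4. The anion comes from carbolithiation of cyclooctatetraene by (E)-dec-8-enyllithium; its bromide from one-position transposition of 10-bromodec-1-ene; the bromosorbate from allylic bromination of methyl sorbate.
5. Ring order: eight-membered ring (bought) → rings A/B → rings C/D, all within the single operation that makes the key bond.

Assumption: the sense of induction of sparteine in step 3 cannot be predicted; both enantiomers are commercial, and the one that gives the drawn series in a pilot run is meant. Route locants C1–C13 are defined under compound 11 in the list.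

## Route

Step 1
Reactants: 1 methyl sorbate (methyl (2E,4E)-hexa-2,4-dienoate)
Product: 2 methyl (2E,4E)-6-bromohexa-2,4-dienoate
Conditions: NBS (1.05 equiv), AIBN (3 mol%), PhCF3, 85 °C, 3 h
Reagents that add atoms: N-bromosuccinimide, O=C1CCC(=O)N1Br
Why: Wohl–Ziegler radical bromination; hydrogen abstraction from the methyl group gives an ester-stabilised pentadienyl radical that takes bromine at its terminus and keeps the conjugated (2E,4E)-dienoate; no stereocentre is formed.

Step 2
Reactants: 3 10-bromodec-1-ene
Product: 4 (E)-10-bromodec-2-ene
Conditions: [Cp*Ru(NCMe)(κ2-P,N-iPr2P(4-tBu-1-Me-imidazol-2-yl))]PF6 (1 mol%), acetone, 40 °C, 4 h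
Reagents that add atoms: none
Why: catalytic alkene transposition (1,3-hydrogen shift through an η3-allyl ruthenium intermediate, the pendant imidazole shuttling the proton); the Cp* ligand hinders re-binding of the internal alkene, so migration stops after one position and gives the (E)-2-alkene (>98% E expected), the primary bromide being inert.

Step 3
Reactants: 4 (E)-10-bromodec-2-ene; 5 cyclooctatetraene; 2 methyl (2E,4E)-6-bromohexa-2,4-dienoate
Product: 11 CNP0133550.1 methyl ester target, via (E)-dec-8-en-1-yllithium 6 (not isolated), via lithium 8-decenylcyclooctatrienide 7 (not isolated), via trans-(1R,8R)-cyclooctatriene 8 (not isolated), via exo-dienoate bicyclooctadiene 9 (not isolated), via endo-dienoate bicyclooctadiene 10 (not isolated)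
Conditions: Li (1% Na, 2.2 equiv), Et2O, −10 °C; then sparteine (1.1 equiv, using the enantiomer that gives (1R,8R)-8), 5 (1.1 equiv), Et2O, −40 → −10 °C, 2 h; cannulate into 2 (1.05 equiv), Et2O, −78 °C, 1 h; aq NH4Cl, aq citric acid wash, Na2SO4; Et2O exchanged for degassed PhMe (5 mM), BHT (5 mol%), 85 °C, 24 h
Reagents that add atoms: none
Why: Proposed new method: tandem carbolithiation / reversed-polarity SN2 alkylation / 6π electrocyclisation / intramolecular Diels–Alder reaction – syn addition of the primary alkyllithium 6 to 5 (a known reaction type, accelerated by the diamine) gives the meso heptatrienyl anion 7, whose Li·sparteine contact ion pair makes the two ring termini diastereotopic, so that one of them is expected to attack the bromomethyl carbon of 2 anti to the decenyl group and set the trans (1R,8R) pair of 8 in the C–C bond-forming event, 2 acting as a doubly vinylogous enolonium equivalent that joins two donor carbons; on warming, 8 closes by disrotatory 6π electrocyclisation to the cis-fused epimers 9 and 10, which interconvert through 8 at 85 °C, and only 10 holds the dienoate under the concave face of the ring C5=C6 bond, so the endiandric-type cycloaddition (suprafacial on the (E,E)-diene, exo orientation enforced by the three-atom C7–C8–C9 tether) drains the equilibrium into 11 and sets C5, C6, C10 and C13 while C2 and C7 are fixed by the productive 6π closure, all eight stereocentres following from the two set in the alkylation; the closest known reaction types are the 1,2-dialkylation of the cyclooctatetraene dianion through the same kind of alkylcyclooctatrienyl anion, sparteine-mediated enantioselective carbolithiation, the enantioselective substitution of sparteine-complexed delocalised organolithiums such as 1-alkylindenyllithiums, and the thermal 8π/6π/Diels–Alder endiandric cascade.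

Notes on step 3:
- The slight excess of 5 ensures that no 6 survives to attack the ester of 2.
- Inverse addition keeps 7 away from the alkylation product, whose CH2 next to the dienoate is acidic.
- The cold quench and the citric acid wash remove sparteine and lithium salts before heating.
- The few percent of unreacted 2 is a spectator at 5 mM and is removed with the final chromatography of 11.

## Compound list

1 | methyl sorbate, methyl (2E,4E)-hexa-2,4-dienoate | C/C=C/C=C/C(=O)OC | starting material
2 | methyl (2E,4E)-6-bromohexa-2,4-dienoate | BrC/C=C/C=C/C(=O)OC | intermediate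
3 | 10-bromodec-1-ene | C=CCCCCCCCCBr | starting material
4 | (E)-10-bromodec-2-ene | C/C=C/CCCCCCCBr | intermediate
5 | cyclooctatetraene | C1=CC=CC=CC=C1 | starting material
6 | (E)-dec-8-en-1-yllithium | [Li]CCCCCCC/C=C/C | intermediate
7 | lithium 8-[(E)-dec-8-en-1-yl]cycloocta-2,4,6-trien-1-ide, as its sparteine complex (meso anion) | C/C=C/CCCCCCCC1[CH-]C=CC=CC=C1.[Li+] | intermediate
8 | methyl (2E,4E)-6-[(1R,8R)-8-[(E)-dec-8-en-1-yl]cycloocta-2,4,6-trien-1-yl]hexa-2,4-dienoate (trans) | C/C=C/CCCCCCC[C@@H]1/C=C\C=C/C=C\[C@H]1C/C=C/C=C/C(=O)OC | intermediate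
9 | methyl (2E,4E)-6-[(1S,6R,7S,8S)-8-[(E)-dec-8-en-1-yl]bicyclo[4.2.0]octa-2,4-dien-7-yl]hexa-2,4-dienoate (cis-fused; dienoate arm exo, decenyl endo; off-path 6π-epimer that returns through 8) | C/C=C/CCCCCCC[C@@H]1[C@@H]2C=CC=C[C@@H]2[C@H]1C/C=C/C=C/C(=O)OC | intermediate
10 | methyl (2E,4E)-6-[(1R,6S,7S,8S)-8-[(E)-dec-8-en-1-yl]bicyclo[4.2.0]octa-2,4-dien-7-yl]hexa-2,4-dienoate (cis-fused; dienoate arm endo, decenyl exo; the isomer that cyclises) | C/C=C/CCCCCCC[C@@H]1[C@H]2C=CC=C[C@H]2[C@H]1C/C=C/C=C/C(=O)OC | intermediate
11 | CNP0133550.1, methyl ester of the endiandric acid A-type tetracycle. Route locants: ring A cyclobutane C1–C2–C7–C8; ring B cyclohexene C2–C3=C4–C5–C6–C7; ring C cyclopentane C6–C7–C8–C9–C10; ring D cyclohexene C5–C6–C10–C11=C12–C13; (E)-dec-8-enyl on C1, CO2Me on C13; 1S,2R,5R,6S,7S,8S,10S,13R; H-2, H-7, H-8, H-6 and H-5 mutually cis, H-1 trans to H-2, H-10 trans to H-6, H-13 cis to H-10 | C/C=C/CCCCCCC[C@@H]1[C@H]2C=C[C@@H]3[C@@H]4[C@H]2[C@H]1C[C@H]4C=C[C@H]3C(=O)OC | target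

## Step count and risks

Total step count: 3. Longest linear sequence: 2 steps (3 → 4 → 11, or 1 → 2 → 11).

**Step 3** is the most likely to fail.
- The dienylic bromide 2 may suffer conjugate addition, electron transfer or deprotonation by the strongly basic anion 7 instead of clean SN2 displacement.
- The terminus selectivity, trans selectivity and ee of the alkylation are unproven.
- At 85 °C, 8 can also open by retro-8π to an achiral tetraene, which would erode the ee.
- A bicyclo[2.2.2] adduct from the ring diene and the side-chain alkene can compete with the desired cycloaddition.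

The fallback sets out from 7 and comes back at 9 and 10. Anion 7, made as in step 3 with the sparteine enantiomer that leads to the (1R,8R)-alcohol, is quenched with ethylene oxide (Et2O, −78 → 0 °C), a two-carbon enolonium equivalent at the alcohol oxidation level that can only react by SN2 ring opening. This gives 2-[(1R,8R)-8-[(E)-dec-8-en-1-yl]cycloocta-2,4,6-trien-1-yl]ethanol F1, which closes at 20 °C to the endo-hydroxyethyl bicyclic alcohol F2 and the exo-hydroxyethyl bicyclic alcohol F3. Dess–Martin oxidation (NaHCO3, CH2Cl2, 0 °C) gives the endo aldehyde F4 and the exo aldehyde F5. Vinylogous Horner–Wadsworth–Emmons olefination with methyl (E)-4-(dimethoxyphosphoryl)but-2-enoate and LiN(SiMe3)2 (THF, −78 → 0 °C) then builds the (2E,4E)-dienoate, giving 10 from F4 and 9 from F5. The purified mixture of 9 and 10 is heated in PhMe as in the last stage of step 3 to give 11. The route grows by three operations, and the thermal stage then starts from clean material.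

**Step 2** is the second risk. Any migration beyond one position, or any (Z)-isomer, gives inseparable homologues that are carried into 11. The fallback sets out from none of the numbered compounds: it replaces starting material 3 by commercial dec-9-yn-1-ol F6 and comes back at 4. KOtBu in DMSO (20 °C) moves the triple bond one position to give dec-8-yn-1-ol F7. Dissolving-metal reduction (Na, liquid NH3, −33 °C) gives (E)-dec-8-en-1-ol F8 with the geometry fixed by the mechanism. An Appel reaction (CBr4, PPh3, CH2Cl2, 0 °C) then gives 4.

**Step 1** is the third risk. The pentadienyl radical can take bromine at C4 as well as at C6, over-bromination gives the dibromide, and HBr can scramble the diene geometry, so 2 may be obtained impure. The fallback sets out from none of the numbered compounds: it replaces starting material 1 by commercial (tert-butyldimethylsilyloxy)acetaldehyde F9 and comes back at 2. Vinylogous Horner–Wadsworth–Emmons olefination with methyl (E)-4-(dimethoxyphosphoryl)but-2-enoate and LiN(SiMe3)2 (THF, −78 → 0 °C) gives methyl (2E,4E)-6-(tert-butyldimethylsilyloxy)hexa-2,4-dienoate F10, the carbon skeleton and both double bonds now built by olefination instead of C–H functionalisation. Direct conversion of the silyl ether into the bromide with Ph3PBr2 (CH2Cl2, 0 → 20 °C) then gives 2.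

Further compounds
F1 | step 3 | 2-[(1R,8R)-8-[(E)-dec-8-en-1-yl]cycloocta-2,4,6-trien-1-yl]ethanol | C/C=C/CCCCCCC[C@@H]1/C=C\C=C/C=C\[C@H]1CCO
F2 | step 3 | 2-[(1R,6S,7S,8S)-8-[(E)-dec-8-en-1-yl]bicyclo[4.2.0]octa-2,4-dien-7-yl]ethanol (hydroxyethyl endo) | C/C=C/CCCCCCC[C@@H]1[C@H]2C=CC=C[C@H]2[C@H]1CCO
F3 | step 3 | 2-[(1S,6R,7S,8S)-8-[(E)-dec-8-en-1-yl]bicyclo[4.2.0]octa-2,4-dien-7-yl]ethanol (hydroxyethyl exo) | C/C=C/CCCCCCC[C@@H]1[C@@H]2C=CC=C[C@@H]2[C@H]1CCO
F4 | step 3 | 2-[(1R,6S,7S,8S)-8-[(E)-dec-8-en-1-yl]bicyclo[4.2.0]octa-2,4-dien-7-yl]acetaldehyde (endo) | C/C=C/CCCCCCC[C@@H]1[C@H]2C=CC=C[C@H]2[C@H]1CC=O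
F5 | step 3 | 2-[(1S,6R,7S,8S)-8-[(E)-dec-8-en-1-yl]bicyclo[4.2.0]octa-2,4-dien-7-yl]acetaldehyde (exo) | C/C=C/CCCCCCC[C@@H]1[C@@H]2C=CC=C[C@@H]2[C@H]1CC=O
F6 | step 2 | dec-9-yn-1-ol | C#CCCCCCCCCO
F7 | step 2 | dec-8-yn-1-ol | CC#CCCCCCCCO
F8 | step 2 | (E)-dec-8-en-1-ol | C/C=C/CCCCCCCO
F9 | step 1 | (tert-butyldimethylsilyloxy)acetaldehyde | O=CCO[Si](C)(C)C(C)(C)C
F10 | step 1 | methyl (2E,4E)-6-(tert-butyldimethylsilyloxy)hexa-2,4-dienoate | COC(=O)/C=C/C=C/CO[Si](C)(C)C(C)(C)C
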